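Retrosynthesis: the chain is cut at C11=C12 and C11′=C12′ (two Wittig reactions on the commercial C10 dialdehyde), then at C8–C9 and C8′–C9′ (palladium couplings with one C4 boronic acid), so that both end groups fall back on a single ring alkyne.
In that ring the bonds C2–C3 and C1–C6 are cut together: the ring has oxygen on C3 and on C6 (1,4 across the ring), the chain carbon C7 on C6 and a methyl on C5. This is the pattern of 3-hydroxy-4-methyl-2-pyrone (ring O becomes O on C3, lactone C=O becomes C7, 3-OH becomes 6-OH); C1–C2 with one C1 methyl as CHO is methacrolein. Their base-catalysed Diels–Alder reaction makes both bonds and keeps C7–O(C3) as a temporary lactone bridge.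
Forward: furoate → pyrone → bicyclic lactone → CHO to CH3 → hydration of C4=C5 on the bicycle → bridge opened (lactol, then alkyne) → C3 inverted by oxidation and directed reduction.
Triol half: hydrostannylation/iodination, Suzuki coupling, Wittig salt. Furanoid half: the same C6 hydroxyl leaves in an anti SN2′ coupling to an allenol that cyclises to the 5,8-epoxide, then Wittig salt. Furanoid salt plus dialdehyde, then triol salt, then desilylation.
Stereochemistry: C6 (and the provisional C3) from the cinchona catalyst in the cycloaddition; C5 from the shape of the bicycle; C3 and C3′ from hydride delivery by the 5-hydroxyl; C8′ relayed from C6′ through the allene axis (centre to axis to centre); alkene geometry from syn metalations, stereoretentive couplings and equilibrated Wittig reactions.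

Key step: step 4

Remark: carotenoid locants are used for positions (ring C1–C6, chain from C7, primes for the furanoid half). The route is written for the catalyst pseudo-enantiomer (quinine- or quinidine-derived) that gives the bridgehead configuration drawn for the cycloadduct.

Step 1
Reactants: 1 methyl 3-methylfuran-2-carboxylate
Product: 2 methyl 2,5-dimethoxy-3-methyl-2,5-dihydrofuran-2-carboxylate (diastereomer mixture)
Conditions: constant-current electrolysis (graphite anode, undivided cell), MeOH, H2SO4 (cat.), −20 °C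
Reagents that add atoms: methanol, CO
Why: Anodic 2,5-dimethoxylation of the furan (Clauson-Kaas alkoxylation) should proceed as on the parent 2-furoate, and the two acetal carbons formed without control become sp2 again in step 3.

Step 2
Reactants: 2 methyl 2,5-dimethoxy-3-methyl-2,5-dihydrofuran-2-carboxylate
Product: 3 methyl 2,5-dimethoxy-3-methyltetrahydrofuran-2-carboxylate (diastereomer mixture)
Conditions: H2 (3 bar), Raney Ni, MeOH, rt
Reagents that add atoms: none
Why: Heterogeneous hydrogenation of the ring double bond leaves acetal, ketal and ester untouched, and the methyl-bearing stereocentre it creates is lost again in step 3.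

Step 3
Reactants: 3 methyl 2,5-dimethoxy-3-methyltetrahydrofuran-2-carboxylate
Product: 5 3-hydroxy-4-methyl-2H-pyran-2-one, via keto acid 4 (not isolated)
Conditions: 1 M aq H2SO4, 80 °C
Reagents that add atoms: water, O
Why: Acid hydrolysis of acetal, ketal and ester unmasks the 1,5-dicarbonyl acid 4, whose enol lactonisation and dehydration (cyclodehydration) should give the 3-hydroxy-2-pyrone.

Step 4
Reactants: 5 3-hydroxy-4-methyl-2H-pyran-2-one; 6 methacrolein
Product: 7 (1R,4S,5S)-4-hydroxy-5,8-dimethyl-3-oxo-2-oxabicyclo[2.2.2]oct-7-ene-5-carbaldehyde (formyl on the side of the lactone bridge)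
Conditions: 9-O-(9-phenanthryl)cupreine or 9-O-(9-phenanthryl)cupreidine (10 mol%, whichever delivers the drawn configuration), Et2O, −20 °C
Reagents that add atoms: none
Why: The tertiary amine of the catalyst deprotonates the 3-hydroxyl of 5 and the resulting 3-oxido-diene (pyrone C3=C4–C5=C6) adds across the C=C bond of 6, either as a concerted asynchronous [4+2] cycloaddition or as Michael addition of pyrone C6 to the β-carbon followed by aldol closure of the enolate α-carbon on C3, the closest known reaction type being the cinchona-alkaloid-catalysed Diels–Alder reaction of 3-hydroxy-2-pyrones with α,β-unsaturated carbonyl compounds. The new cyclohexene ring (carotenoid C1–C6) closes by intermolecular [4+2] annulation (a 6-exo-trig aldol in the stepwise picture), and because the diene is cyclic the lactone remains as a two-atom bridge, giving the 2-oxabicyclo[2.2.2]octene. The two bridgehead stereocentres (the tertiary carbinol and the C–O carbon) are set together by the face of the pyronate left open in the chiral ion pair (quinuclidinium on the oxido group, 6′-OH hydrogen-bonded to the aldehyde), and their relative configuration is fixed by the bridge. The quaternary formyl-bearing carbon is set by the exo or endo approach of 6 and needs no control, because step 5 turns CHO into the second methyl. The step needs regioselectivity (formyl-bearing carbon next to the carbinol, CH2 next to the C–O carbon), secured by the polarisation of the 1-oxido-diene with its largest HOMO coefficient at pyrone C6, and enantiofacial selectivity, secured by the bifunctional catalyst.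

Step 5
Reactants: 7 (1R,4S,5S)-4-hydroxy-5,8-dimethyl-3-oxo-2-oxabicyclo[2.2.2]oct-7-ene-5-carbaldehyde
Product: 9 (1R,4R)-4-hydroxy-5,5,8-trimethyl-2-oxabicyclo[2.2.2]oct-7-en-3-one, via tosylhydrazone 8 (not isolated)
Conditions: TsNHNH2, EtOH, rt; then catecholborane, CHCl3, 0 °C; NaOAc·3H2O, reflux
Reagents that add atoms: none
Why: Caglioti-type reduction of the tosylhydrazone (hydride addition to C=N, then acetate-induced loss of sulfinate and N2) should turn the neopentyl formyl group into methyl without strong base, so that the β-hydroxy aldehyde cannot undergo retro-aldol cleavage, and it erases the stereocentre at the quaternary carbon.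

Step 6
Reactants: 9 (1R,4R)-4-hydroxy-5,5,8-trimethyl-2-oxabicyclo[2.2.2]oct-7-en-3-one
Product: 11 (1R,4R,8R)-4,8-dihydroxy-5,5,8-trimethyl-2-oxabicyclo[2.2.2]octan-3-one, via hydroperoxide 10 (not isolated)
Conditions: Mn(dpm)3 (cat.), PhSiH3, O2 (1 atm), i-PrOH/CH2Cl2, 0 °C → rt; then P(OEt)3
Reagents that add atoms: dioxygen, O=O
Why: Mukaiyama hydration (hydrogen-atom transfer to the CH end of the trisubstituted alkene, trapping of the tertiary radical by O2) gives the Markovnikov alcohol, and O2 should enter from the side of the flat lactone bridge because the other side is blocked by the syn methyl of the CMe2 bridge, which sets C5 with its hydroxyl cis to C7.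

Step 7
Reactants: 11 (1R,4R,8R)-4,8-dihydroxy-5,5,8-trimethyl-2-oxabicyclo[2.2.2]octan-3-one
Product: 12 (1R,4R,8R)-5,5,8-trimethyl-2-oxabicyclo[2.2.2]octane-3,4,8-triol (lactol, anomer mixture)
Conditions: DIBAL-H (i-Bu2AlH, excess), CH2Cl2, −78 °C; Rochelle salt work-up
Reagents that add atoms: none
Why: Low-temperature DIBAL-H reduction of a lactone stops at the lactol because the aluminium hemiacetal is stable at −78 °C, and the anomeric centre it creates disappears in step 8.

Step 8
Reactants: 12 (1R,4R,8R)-5,5,8-trimethyl-2-oxabicyclo[2.2.2]octane-3,4,8-triol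
Product: 13 (1S,2R,4R)-1-ethynyl-2,6,6-trimethylcyclohexane-1,2,4-triol
Conditions: dimethyl (1-diazo-2-oxopropyl)phosphonate, K2CO3, MeOH, 0 °C → rt
Reagents that add atoms: dimethyl (1-diazo-2-oxopropyl)phosphonate, CC(=O)C(=[N+]=[N-])P(=O)(OC)OC
Why: Ohira–Bestmann homologation of the open hydroxy-aldehyde form of the strained bicyclic lactol converts C7 into the terminal alkyne and frees the C3 hydroxyl without touching the existing stereocentres.

Step 9
Reactants: 13 (1S,2R,4R)-1-ethynyl-2,6,6-trimethylcyclohexane-1,2,4-triol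
Product: 14 (3R,4S)-4-ethynyl-3,4-dihydroxy-3,5,5-trimethylcyclohexan-1-one
Conditions: Pr4N[RuO4] (5 mol%), NMO, 4 Å MS, CH2Cl2, 0 °C → rt
Reagents that add atoms: none
Why: Ley–Griffith oxidation is selective for the only secondary hydroxyl, the two tertiary alcohols and the alkyne being inert, and its neutral conditions should spare the β-hydroxy ketone from dehydration.

Step 10
Reactants: 14 (3R,4S)-4-ethynyl-3,4-dihydroxy-3,5,5-trimethylcyclohexan-1-one
Product: 15 (1S,2R,4S)-1-ethynyl-2,6,6-trimethylcyclohexane-1,2,4-triol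
Conditions: Me4NBH(OAc)3, MeCN/AcOH, −30 °C
Reagents that add atoms: none
Why: Evans–Saksena reduction, in which the axial 5-hydroxyl binds the triacetoxyborohydride and delivers hydride to its own face of the C3 ketone, should place the new 3-hydroxyl trans to 5-OH (3S) and so correct the configuration imposed by the lactone bridge.

Step 11
Reactants: 15 (1S,2R,4S)-1-ethynyl-2,6,6-trimethylcyclohexane-1,2,4-triol
Product: 16 (1S,2R,4S)-4-(tert-butyldimethylsilyloxy)-1-ethynyl-2,6,6-trimethylcyclohexane-1,2-diol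
Conditions: TBSCl, imidazole, DMF, rt
Reagents that add atoms: tert-butyldimethylsilyl chloride, CC(C)(C)[Si](C)(C)Cl
Why: Silylation with TBSCl and imidazole is selective for the secondary equatorial hydroxyl over the two hindered tertiary ones.

Step 12
Reactants: 17 but-2-yn-1-ol
Product: 19 [(Z)-4-hydroxybut-2-en-2-yl]boronic acid, via pinacol boronate 18 (not isolated)
Conditions: CuCl (5 mol%), Xantphos (5 mol%), NaOt-Bu (10 mol%), B2pin2, MeOH, THF, rt; then NaIO4, NH4OAc, acetone/H2O, rt
Reagents that add atoms: bis(pinacolato)diboron, CC1(C)OB(OC1(C)C)B1OC(C)(C)C(C)(C)O1; water, O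
Why: Copper-catalysed borylcupration and protonation of the propargylic alcohol is a syn addition that places boron on the carbon remote from oxygen and so fixes the trisubstituted alkene geometry, and periodate cleavage of the pinacol ester then frees the boronic acid.

Step 13
Reactants: 16 (1S,2R,4S)-4-(tert-butyldimethylsilyloxy)-1-ethynyl-2,6,6-trimethylcyclohexane-1,2-diol
Product: 21 (1R,2R,4S)-4-(tert-butyldimethylsilyloxy)-1-[(E)-2-iodoethenyl]-2,6,6-trimethylcyclohexane-1,2-diol, via vinylstannane 20 (not isolated)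
Conditions: Bu3SnH, PdCl2(PPh3)2 (2 mol%), THF, 0 °C; then I2, CH2Cl2, 0 °C
Reagents that add atoms: iodine, II
Why: Palladium-catalysed hydrostannylation of the terminal alkyne is a syn addition that, next to a quaternary propargylic carbon, places tin at the terminus (E), and iododestannylation proceeds with retention.

Step 14
Reactants: 21 (1R,2R,4S)-4-(tert-butyldimethylsilyloxy)-1-[(E)-2-iodoethenyl]-2,6,6-trimethylcyclohexane-1,2-diol; 19 [(Z)-4-hydroxybut-2-en-2-yl]boronic acid
Product: 22 (2E,4E)-5-[(1R,2R,4S)-4-(tert-butyldimethylsilyloxy)-1,2-dihydroxy-2,6,6-trimethylcyclohexyl]-3-methylpenta-2,4-dien-1-ol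
Conditions: Pd(PPh3)4 (5 mol%), K3PO4, THF/H2O, 40 °C
Reagents that add atoms: none
Why: Suzuki–Miyaura coupling of the alkenyl iodide with the alkenylboronic acid joins C8 to C9 with retention of both alkene geometries.

Step 15
Reactants: 22 (2E,4E)-5-[(1R,2R,4S)-4-(tert-butyldimethylsilyloxy)-1,2-dihydroxy-2,6,6-trimethylcyclohexyl]-3-methylpenta-2,4-dien-1-ol
Product: 24 [(2E,4E)-5-[(1R,2R,4S)-4-(tert-butyldimethylsilyloxy)-1,2-dihydroxy-2,6,6-trimethylcyclohexyl]-3-methylpenta-2,4-dienyl]triphenylphosphonium bromide, via allylic bromide 23 (not isolated)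
Conditions: CBr4, PPh3, 2,6-lutidine, CH2Cl2, −30 °C; then PPh3, MeCN, rt
Reagents that add atoms: triphenylphosphine, c1ccc(cc1)P(c1ccccc1)c1ccccc1; carbon tetrabromide, BrC(Br)(Br)Br
Why: Appel bromination is selective for the primary allylic hydroxyl (the tertiary alcohols do not react at low temperature and lutidine keeps the medium non-acidic), and SN2 displacement by PPh3 gives the Wittig salt.

Step 16
Reactants: 16 (1S,2R,4S)-4-(tert-butyldimethylsilyloxy)-1-ethynyl-2,6,6-trimethylcyclohexane-1,2-diol; 19 [(Z)-4-hydroxybut-2-en-2-yl]boronic acid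
Product: 25 (2E)-5-[(2R,4S)-4-(tert-butyldimethylsilyloxy)-2-hydroxy-2,6,6-trimethylcyclohexylidene]-3-methylpenta-2,4-dien-1-ol (allene axis S)
Conditions: Pd(PPh3)4 (5 mol%), 1,4-dioxane, 80 °C
Reagents that add atoms: none
Why: In this palladium-catalysed direct coupling of a tertiary propargylic alcohol with a boronic acid (hydroxyl activated as its borate), zerovalent palladium attacks the alkyne terminus anti to the C6–O bond (SN2′) and transmetalation and reductive elimination occur with retention, so the butenyl group should arrive on the face opposite to the leaving oxygen and translate the C6 centre into the S allene axis, while the neighbouring 5-hydroxyl needs no protection because only the propargylic C–O bond can ionise.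

Step 17
Reactants: 25 (2E)-5-[(2R,4S)-4-(tert-butyldimethylsilyloxy)-2-hydroxy-2,6,6-trimethylcyclohexylidene]-3-methylpenta-2,4-dien-1-ol
Product: 26 (2E)-3-[(2R,6S,7aR)-6-(tert-butyldimethylsilyloxy)-4,4,7a-trimethyl-2,4,5,6,7,7a-hexahydro-1-benzofuran-2-yl]but-2-en-1-ol
Conditions: AgNO3 (20 mol%), CaCO3, acetone/H2O, rt, dark
Reagents that add atoms: none
Why: Silver-catalysed cycloisomerisation of the α-allenol (5-endo-trig attack of the tertiary hydroxyl on the activated distal allene carbon, then protodemetalation) is stereospecific, the butenyl group staying on the face it occupied in the allene, so the axis should set C8′ as R, trans to the C5′ methyl.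

Step 18
Reactants: 26 (2E)-3-[(2R,6S,7aR)-6-(tert-butyldimethylsilyloxy)-4,4,7a-trimethyl-2,4,5,6,7,7a-hexahydro-1-benzofuran-2-yl]but-2-en-1-ol
Product: 28 [(2E)-3-[(2R,6S,7aR)-6-(tert-butyldimethylsilyloxy)-4,4,7a-trimethyl-2,4,5,6,7,7a-hexahydro-1-benzofuran-2-yl]but-2-enyl]triphenylphosphonium bromide, via allylic bromide 27 (not isolated)
Conditions: CBr4, PPh3, 2,6-lutidine, CH2Cl2, −30 °C; then PPh3, MeCN, rt
Reagents that add atoms: triphenylphosphine, c1ccc(cc1)P(c1ccccc1)c1ccccc1; carbon tetrabromide, BrC(Br)(Br)Br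
Why: Appel bromination of the primary allylic alcohol under buffered, non-acidic conditions followed by SN2 displacement with PPh3 gives the Wittig salt without ionising the bis-allylic cyclic ether.

Step 19
Reactants: 28 furanoid C15 phosphonium bromide; 29 (2E,4E,6E)-2,7-dimethylocta-2,4,6-trienedial
Product: 31 (2E,4E,6E,8E,10E)-11-[(2R,6S,7aR)-6-(tert-butyldimethylsilyloxy)-4,4,7a-trimethyl-2,4,5,6,7,7a-hexahydro-1-benzofuran-2-yl]-2,7-dimethyldodeca-2,4,6,8,10-pentaenal, via ylide 30 (not isolated)
Conditions: 29 (3 equiv), NaOMe, CH2Cl2/MeOH, −10 °C → rt; then EtOAc, 60 °C (Z to E equilibration)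
Reagents that add atoms: none
Why: Wittig olefination of the allylic ylide with an excess of the symmetrical dialdehyde should give the mono-adduct, and thermal equilibration converts the hindered 11′Z isomer into the E isomer.

Step 20
Reactants: 24 triol C15 phosphonium bromide; 31 furanoid C25 aldehyde
Product: 33 3,3′-bis-O-(tert-butyldimethylsilyl) ether of the target, via ylide 32 (not isolated)
Conditions: NaOMe, CH2Cl2/MeOH, 0 °C → rt; then EtOAc, 60 °C (Z to E equilibration), crystallisation
Reagents that add atoms: none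
Why: The second Wittig olefination completes the C40 chain, the free tertiary hydroxyls being tolerated by the ylide, and the hindered 11Z isomer is equilibrated thermally to the all-E compound.

Step 21
Reactants: 33 3,3′-bis-O-(tert-butyldimethylsilyl) ether of the target
Product: 34 (all-E,3S,5R,6R,3′S,5′R,8′R)-5′,8′-epoxy-5,6,5′,8′-tetrahydro-β,β-carotene-3,5,6,3′-tetrol
Conditions: TBAF, THF, 0 °C → rt
Reagents that add atoms: none
Why: Fluoride cleavage of the two secondary silyl ethers under non-acidic conditions should spare the acid-labile allylic tertiary diol and the bis-allylic cyclic ether.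

Compound list
1 | methyl 3-methylfuran-2-carboxylate | COC(=O)c1occc1C | starting material
2 | methyl 2,5-dimethoxy-3-methyl-2,5-dihydrofuran-2-carboxylate (diastereomer mixture) | COC(=O)C1(OC)OC(OC)C=C1C | intermediate
3 | methyl 2,5-dimethoxy-3-methyltetrahydrofuran-2-carboxylate (diastereomer mixture) | COC(=O)C1(OC)OC(OC)CC1C | intermediate
4 | 3-methyl-2,5-dioxopentanoic acid (racemic, not isolated) | CC(CC=O)C(=O)C(=O)O | intermediate
5 | 3-hydroxy-4-methyl-2H-pyran-2-one | Cc1ccoc(=O)c1O | intermediate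
6 | methacrolein | CC(=C)C=O | starting material
7 | (1R,4S,5S)-4-hydroxy-5,8-dimethyl-3-oxo-2-oxabicyclo[2.2.2]oct-7-ene-5-carbaldehyde | O=C1O[C@H]2C=C(C)[C@]1(O)[C@@](C)(C=O)C2 | intermediate
8 | N-tosylhydrazone of 7 (not isolated) | O=C1O[C@H]2C=C(C)[C@]1(O)[C@@](C)(/C=N/NS(=O)(=O)c1ccc(C)cc1)C2 | intermediate
9 | (1R,4R)-4-hydroxy-5,5,8-trimethyl-2-oxabicyclo[2.2.2]oct-7-en-3-one | O=C1O[C@H]2C=C(C)[C@]1(O)C(C)(C)C2 | intermediate
10 | (1R,4R,8R)-8-hydroperoxy-4-hydroxy-5,5,8-trimethyl-2-oxabicyclo[2.2.2]octan-3-one (not isolated) | O=C1O[C@H]2C[C@@](C)(OO)[C@]1(O)C(C)(C)C2 | intermediate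
11 | (1R,4R,8R)-4,8-dihydroxy-5,5,8-trimethyl-2-oxabicyclo[2.2.2]octan-3-one | O=C1O[C@H]2C[C@@](C)(O)[C@]1(O)C(C)(C)C2 | intermediate
12 | (1R,4R,8R)-5,5,8-trimethyl-2-oxabicyclo[2.2.2]octane-3,4,8-triol (lactol, anomer mixture) | OC1O[C@H]2C[C@@](C)(O)[C@]1(O)C(C)(C)C2 | intermediate
13 | (1S,2R,4R)-1-ethynyl-2,6,6-trimethylcyclohexane-1,2,4-triol (4-OH cis to 2-OH) | C#C[C@@]1(O)C(C)(C)C[C@@H](O)C[C@@]1(C)O | intermediate
14 | (3R,4S)-4-ethynyl-3,4-dihydroxy-3,5,5-trimethylcyclohexan-1-one | C#C[C@@]1(O)C(C)(C)CC(=O)C[C@@]1(C)O | intermediate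
15 | (1S,2R,4S)-1-ethynyl-2,6,6-trimethylcyclohexane-1,2,4-triol (4-OH trans to 2-OH, cis to 1-OH) | C#C[C@@]1(O)C(C)(C)C[C@H](O)C[C@@]1(C)O | intermediate
16 | (1S,2R,4S)-4-(tert-butyldimethylsilyloxy)-1-ethynyl-2,6,6-trimethylcyclohexane-1,2-diol | C#C[C@@]1(O)C(C)(C)C[C@H](O[Si](C)(C)C(C)(C)C)C[C@@]1(C)O | intermediate
17 | but-2-yn-1-ol | CC#CCO | starting material
18 | (Z)-3-(4,4,5,5-tetramethyl-1,3,2-dioxaborolan-2-yl)but-2-en-1-ol (not isolated) | C/C(=C\CO)B1OC(C)(C)C(C)(C)O1 | intermediate
19 | [(Z)-4-hydroxybut-2-en-2-yl]boronic acid | C/C(=C\CO)B(O)O | intermediate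
20 | (1R,2R,4S)-4-(tert-butyldimethylsilyloxy)-2,6,6-trimethyl-1-[(E)-2-(tributylstannyl)ethenyl]cyclohexane-1,2-diol (not isolated) | CCCC[Sn](CCCC)(CCCC)/C=C/[C@@]1(O)C(C)(C)C[C@H](O[Si](C)(C)C(C)(C)C)C[C@@]1(C)O | intermediate
21 | (1R,2R,4S)-4-(tert-butyldimethylsilyloxy)-1-[(E)-2-iodoethenyl]-2,6,6-trimethylcyclohexane-1,2-diol | I/C=C/[C@@]1(O)C(C)(C)C[C@H](O[Si](C)(C)C(C)(C)C)C[C@@]1(C)O | intermediate
22 | (2E,4E)-5-[(1R,2R,4S)-4-(tert-butyldimethylsilyloxy)-1,2-dihydroxy-2,6,6-trimethylcyclohexyl]-3-methylpenta-2,4-dien-1-ol | OC/C=C(C)/C=C/[C@@]1(O)C(C)(C)C[C@H](O[Si](C)(C)C(C)(C)C)C[C@@]1(C)O | intermediate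
23 | allylic bromide of 22 (not isolated) | BrC/C=C(C)/C=C/[C@@]1(O)C(C)(C)C[C@H](O[Si](C)(C)C(C)(C)C)C[C@@]1(C)O | intermediate
24 | [(2E,4E)-5-[(1R,2R,4S)-4-(tert-butyldimethylsilyloxy)-1,2-dihydroxy-2,6,6-trimethylcyclohexyl]-3-methylpenta-2,4-dienyl]triphenylphosphonium bromide | [Br-].C(/C=C(C)/C=C/[C@@]1(O)C(C)(C)C[C@H](O[Si](C)(C)C(C)(C)C)C[C@@]1(C)O)[P+](c1ccccc1)(c1ccccc1)c1ccccc1 | intermediate
25 | (2E)-5-[(2R,4S)-4-(tert-butyldimethylsilyloxy)-2-hydroxy-2,6,6-trimethylcyclohexylidene]-3-methylpenta-2,4-dien-1-ol, allene axis S | [H]C(/C(C)=C/CO)=[C@@]=C1C(C)(C)C[C@H](O[Si](C)(C)C(C)(C)C)C[C@@]1(C)O | intermediate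
26 | (2E)-3-[(2R,6S,7aR)-6-(tert-butyldimethylsilyloxy)-4,4,7a-trimethyl-2,4,5,6,7,7a-hexahydro-1-benzofuran-2-yl]but-2-en-1-ol | OC/C=C(C)/[C@H]1C=C2C(C)(C)C[C@H](O[Si](C)(C)C(C)(C)C)C[C@@]2(C)O1 | intermediate
27 | allylic bromide of 26 (not isolated) | BrC/C=C(C)/[C@H]1C=C2C(C)(C)C[C@H](O[Si](C)(C)C(C)(C)C)C[C@@]2(C)O1 | intermediate
28 | [(2E)-3-[(2R,6S,7aR)-6-(tert-butyldimethylsilyloxy)-4,4,7a-trimethyl-2,4,5,6,7,7a-hexahydro-1-benzofuran-2-yl]but-2-enyl]triphenylphosphonium bromide | [Br-].C(/C=C(C)/[C@H]1C=C2C(C)(C)C[C@H](O[Si](C)(C)C(C)(C)C)C[C@@]2(C)O1)[P+](c1ccccc1)(c1ccccc1)c1ccccc1 | intermediate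
29 | (2E,4E,6E)-2,7-dimethylocta-2,4,6-trienedial | O=C/C(C)=C/C=C/C=C(C)/C=O | starting material
30 | triphenylphosphonium ylide of 28 (not isolated) | C(/C=C(C)/[C@H]1C=C2C(C)(C)C[C@H](O[Si](C)(C)C(C)(C)C)C[C@@]2(C)O1)=P(c1ccccc1)(c1ccccc1)c1ccccc1 | intermediate
31 | (2E,4E,6E,8E,10E)-11-[(2R,6S,7aR)-6-(tert-butyldimethylsilyloxy)-4,4,7a-trimethyl-2,4,5,6,7,7a-hexahydro-1-benzofuran-2-yl]-2,7-dimethyldodeca-2,4,6,8,10-pentaenal | O=C/C(C)=C/C=C/C=C(C)/C=C/C=C(C)/[C@H]1C=C2C(C)(C)C[C@H](O[Si](C)(C)C(C)(C)C)C[C@@]2(C)O1 | intermediate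
32 | triphenylphosphonium ylide of 24 (not isolated) | C(/C=C(C)/C=C/[C@@]1(O)C(C)(C)C[C@H](O[Si](C)(C)C(C)(C)C)C[C@@]1(C)O)=P(c1ccccc1)(c1ccccc1)c1ccccc1 | intermediate
33 | 3,3′-bis-O-(tert-butyldimethylsilyl) ether of 34 (all-E) | CC(/C=C/C=C(C)/C=C/[C@@]1(O)C(C)(C)C[C@H](O[Si](C)(C)C(C)(C)C)C[C@@]1(C)O)=C\C=C\C=C(C)\C=C\C=C(/C)[C@H]1C=C2C(C)(C)C[C@H](O[Si](C)(C)C(C)(C)C)C[C@@]2(C)O1 | intermediate
34 | (all-E,3S,5R,6R,3′S,5′R,8′R)-5′,8′-epoxy-5,6,5′,8′-tetrahydro-β,β-carotene-3,5,6,3′-tetrol | CC(/C=C/C=C(C)/C=C/[C@@]1(O)C(C)(C)C[C@H](O)C[C@@]1(C)O)=C\C=C\C=C(C)\C=C\C=C(/C)[C@H]1C=C2C(C)(C)C[C@H](O)C[C@@]2(C)O1 | target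

Total step count: 21. Longest linear sequence: 17 steps (steps 1–11 and 16–21).

Steps most likely to fail

Step 16. The unactivated tertiary hydroxyl may fail to ionise, or the allenylpalladium intermediate may equilibrate and erode the centre-to-axis transfer. The fallback sets out from 16: both tertiary hydroxyls are acylated (LiHMDS, ClCO2Me, THF, −78 → 0 °C) to the bis(methyl carbonate) F1. Zerovalent palladium (Pd2(dba)3, PPh3, THF, rt) ionises only the propargylic carbonate and couples it in the anti SN2′ sense with pinacol boronate 18 (isolated after the first stage of step 12 for this purpose), giving the allenyl 5-carbonate F2. K2CO3 in MeOH then removes the remaining carbonate and the route is rejoined at 25.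

Step 8. Under the basic conditions the α,β-dihydroxy aldehyde may undergo α-ketol ring expansion or retro-aldol ring opening before it is homologated. The fallback sets out from 11: silylation (TMSOTf, 2,6-lutidine, CH2Cl2) gives the bis(trimethylsilyl) ether lactone F3, DIBAL-H at −78 °C gives the silylated lactol F4, and the Ohira–Bestmann reaction gives the silylated alkyne F5, in which no free alkoxide flanks the aldehyde at any stage. Extended treatment with K2CO3 in MeOH strips both trimethylsilyl groups and rejoins the route at 13.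

Step 4. Enantiofacial discrimination may be insufficient with the small α-branched enal, or the adduct may revert. The fallback sets out from 5 and 6: with Et3N as achiral base the racemic adduct F6 is made and reduced as in step 5 to the racemic lactone F7. LiOH in THF/H2O opens it to the racemic cis-hydroxy acid F8, which is resolved by crystallisation of the 1-phenylethylammonium salt F9 of the required acid (using the amine enantiomer that gives the less soluble salt with this acid). Acidification and relactonisation (EDC·HCl, DMAP, CH2Cl2) return to 9.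

Further compounds
F1 | step 16 | (1S,2R,4S)-4-(tert-butyldimethylsilyloxy)-1-ethynyl-2,6,6-trimethylcyclohexane-1,2-diyl bis(methyl carbonate) | C#C[C@@]1(OC(=O)OC)C(C)(C)C[C@H](O[Si](C)(C)C(C)(C)C)C[C@@]1(C)OC(=O)OC
F2 | step 16 | methyl carbonate of 25 at the tertiary hydroxyl (allene axis S) | [H]C(/C(C)=C/CO)=[C@@]=C1C(C)(C)C[C@H](O[Si](C)(C)C(C)(C)C)C[C@@]1(C)OC(=O)OC
F3 | step 8 | (1R,4R,8R)-5,5,8-trimethyl-4,8-bis(trimethylsilyloxy)-2-oxabicyclo[2.2.2]octan-3-one | O=C1O[C@H]2C[C@@](C)(O[Si](C)(C)C)[C@]1(O[Si](C)(C)C)C(C)(C)C2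
F4 | step 8 | (1R,4R,8R)-5,5,8-trimethyl-4,8-bis(trimethylsilyloxy)-2-oxabicyclo[2.2.2]octan-3-ol (anomer mixture) | OC1O[C@H]2C[C@@](C)(O[Si](C)(C)C)[C@]1(O[Si](C)(C)C)C(C)(C)C2
F5 | step 8 | 1,2-bis-O-trimethylsilyl ether of 13 | C#C[C@@]1(O[Si](C)(C)C)C(C)(C)C[C@@H](O)C[C@@]1(C)O[Si](C)(C)C
F6 | step 4 | racemic 4-hydroxy-5,8-dimethyl-3-oxo-2-oxabicyclo[2.2.2]oct-7-ene-5-carbaldehyde | O=C1OC2C=C(C)C1(O)C(C)(C=O)C2
F7 | step 4 | racemic 4-hydroxy-5,5,8-trimethyl-2-oxabicyclo[2.2.2]oct-7-en-3-one | O=C1OC2C=C(C)C1(O)C(C)(C)C2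
F8 | step 4 | racemic cis-1,4-dihydroxy-2,6,6-trimethylcyclohex-2-ene-1-carboxylic acid | OC(=O)C1(O)C(C)=CC(O)CC1(C)C
F9 | step 4 | 1-phenylethylammonium (1R,4R)-1,4-dihydroxy-2,6,6-trimethylcyclohex-2-ene-1-carboxylate (single amine enantiomer, its configuration not encoded in the SMILES) | CC([NH3+])c1ccccc1.[O-]C(=O)[C@]1(O)C(C)=C[C@H](O)CC1(C)C
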